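**Retrosynthetic overview**

- The C3 prenyl group comes last: cross-metathesis of a C3 allyl group, itself put on the finished bicycle by radical allylation of a C3 iodide (attack anti to the lactone bridge).
- Both rings form in one flask from an acyclic keto diester. A Dieckmann closure gives the lactone (ring B) as a 5-acyl-3,3-diprenylfuran-2,4-dione enolate. An enantiotopic-group-selective iodocarbocyclization of that enolate onto one of its two identical prenyl groups then closes the cyclohexanone (ring A, C5–C4 bond between two quaternary carbons).
- The acyclic precursor is a mixed malonate built from dimethyl malonate, two prenyl bromides and 1-bromo-3-methylbutan-2-one.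
- Ring order: B, then A, in the same operation. C1 and C5 are set together by a chiral titanium enolate; C3 is set afterwards by substrate control.

Assumption: the (R,R)-TADDOLate titanium enolate is taken to leave open the face that leads to the (1R,5R) bicycle; this sense is assigned by analogy, not established, and the (S,S) ligand is used if the induction proves opposite.

**Step 1**
Reactants: 1 dimethyl malonate; 2 1-bromo-3-methylbut-2-ene (prenyl bromide)
Product: 3 dimethyl 2,2-bis(3-methylbut-2-en-1-yl)propanedioate
Conditions: NaH (2.3 equiv), 2 (2.3 equiv), THF–DMF 4:1, 0 to 50 °C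
Reagents that add atoms: 1-bromo-3-methylbut-2-ene, CC(C)=CCBr
Why: Malonic ester synthesis, two successive SN2 C-alkylations of the malonate enolate with a reactive allylic bromide; no stereocenter is formed.

**Step 2**
Reactants: 3 dimethyl 2,2-bis(3-methylbut-2-en-1-yl)propanedioate
Product: 4 2-(methoxycarbonyl)-5-methyl-2-(3-methylbut-2-en-1-yl)hex-4-enoic acid
Conditions: KOH (1.05 equiv), MeOH–H2O 9:1, 60 °C; then cold 1 M HCl to pH 3
Reagents that add atoms: potassium hydroxide, [K+].[OH-]
Why: Mono-saponification; after the first hydrolysis the neighbouring carboxylate shields the hindered second ester, so one equivalent of hydroxide stops at the half ester, and the carbon stays achiral because its two prenyl groups are identical.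

**Step 3**
Reactants: 4 2-(methoxycarbonyl)-5-methyl-2-(3-methylbut-2-en-1-yl)hex-4-enoic acid; 5 1-bromo-3-methylbutan-2-one
Product: 6 1-methyl 3-(3-methyl-2-oxobutyl) 2,2-bis(3-methylbut-2-en-1-yl)propanedioate
Conditions: KHCO3 (1.5 equiv), 5 (1.1 equiv), DMF, 23 °C
Reagents that add atoms: 1-bromo-3-methylbutan-2-one, CC(C)C(=O)CBr
Why: SN2 O-alkylation of the carboxylate by the activated α-bromo ketone under a base too weak to enolize the product; no stereocenter is formed.

**Step 4**
Reactants: 6 1-methyl 3-(3-methyl-2-oxobutyl) 2,2-bis(3-methylbut-2-en-1-yl)propanedioate; 7 iodine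
Product: 9 (1R,3R,5R)-3-iodo-4,4-dimethyl-1-(3-methylbut-2-en-1-yl)-5-(2-methylpropanoyl)-6-oxabicyclo[3.2.1]octane-7,8-dione, via furandione enolate 8 (not isolated)
Conditions: LiN(SiMe3)2 (2.1 equiv), THF, −78 to 23 °C; then TiCl2(TADDOLate) [TADDOLate = (4R,5R)-2,2-dimethyl-α,α,α′,α′-tetraphenyl-1,3-dioxolane-4,5-dimethanolate, 1.1 equiv], CH2Cl2, −78 °C; then I2 (2.0 equiv), −78 to −30 °C, dark; aq. Na2S2O3/NaHCO3 work-up
Reagents that add atoms: iodine, II
Why: Proposed new method: the enolate of the 2-oxoalkyl ester closes the furan-2,4-dione by a Lacey–Dieckmann-type Claisen condensation (driven by the acidic C5–H of the product, and with the same outcome whichever ester carbonyl is attacked because C3 carries two identical prenyl groups), and the resulting chiral tetravalent-titanium β-diketonate then attacks through C5 the tertiary end of the iodonium ion of the prenyl group on the face left open by the TADDOLate (6-endo, Markovnikov), which closes ring A, makes the C5–C4 bond and fixes C1 and C5 together (the lactone bridge can only be cis; iodine sits equatorial in the chair transition state); the closest known reaction types are the titanium TADDOLate-mediated enantioselective and enantiotopic-group-selective iodocarbocyclization of alkenyl malonates and the iodonium-induced carbocyclization of β-diketones used for bicyclic polyprenylated acylphloroglucinol cores.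

**Step 5**
Reactants: 9 (1R,3R,5R)-3-iodo-4,4-dimethyl-1-(3-methylbut-2-en-1-yl)-5-(2-methylpropanoyl)-6-oxabicyclo[3.2.1]octane-7,8-dione; 10 allyltributylstannane
Product: 11 (1R,3R,5R)-4,4-dimethyl-1-(3-methylbut-2-en-1-yl)-5-(2-methylpropanoyl)-3-(prop-2-en-1-yl)-6-oxabicyclo[3.2.1]octane-7,8-dione
Conditions: Bu3SnCH2CH=CH2 (3 equiv), AIBN (0.2 equiv), benzene, 80 °C
Reagents that add atoms: allyltributylstannane, C=CC[Sn](CCCC)(CCCC)CCCC
Why: Keck radical allylation; the planar C3 radical (the iodide configuration is erased) is trapped from the equatorial direction because the axial face is blocked by the two-atom lactone bridge, giving the equatorial (3R) allyl group, and cyclization onto the C1 prenyl group is impossible because that group is locked equatorial.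

**Step 6**
Reactants: 11 (1R,3R,5R)-4,4-dimethyl-1-(3-methylbut-2-en-1-yl)-5-(2-methylpropanoyl)-3-(prop-2-en-1-yl)-6-oxabicyclo[3.2.1]octane-7,8-dione; 12 2-methylbut-2-ene
Product: 13 (1R,3R,5R)-4,4-dimethyl-1,3-bis(3-methylbut-2-en-1-yl)-5-(2-methylpropanoyl)-6-oxabicyclo[3.2.1]octane-7,8-dione
Conditions: second-generation Grubbs catalyst RuCl2(=CHPh)(PCy3)(H2IMes) (5 mol %), 2-methylbut-2-ene/CH2Cl2 1:1, 40 °C
Reagents that add atoms: 2-methylbut-2-ene, CC=C(C)C
Why: Olefin cross-metathesis converts the terminal allyl group into prenyl, while the existing trisubstituted prenyl alkene only exchanges degenerately and no stereocenter is touched.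

**Compound list**

1 | dimethyl malonate | COC(=O)CC(=O)OC | starting material
2 | 1-bromo-3-methylbut-2-ene (prenyl bromide) | CC(C)=CCBr | starting material
3 | dimethyl 2,2-bis(3-methylbut-2-en-1-yl)propanedioate | COC(=O)C(CC=C(C)C)(CC=C(C)C)C(=O)OC | intermediate
4 | 2-(methoxycarbonyl)-5-methyl-2-(3-methylbut-2-en-1-yl)hex-4-enoic acid (achiral) | COC(=O)C(CC=C(C)C)(CC=C(C)C)C(=O)O | intermediate
5 | 1-bromo-3-methylbutan-2-one | CC(C)C(=O)CBr | starting material
6 | 1-methyl 3-(3-methyl-2-oxobutyl) 2,2-bis(3-methylbut-2-en-1-yl)propanedioate | COC(=O)C(CC=C(C)C)(CC=C(C)C)C(=O)OCC(=O)C(C)C | intermediate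
7 | iodine | II | starting material
8 | 5-(2-methylpropanoyl)-3,3-bis(3-methylbut-2-en-1-yl)furan-2,4(3H,5H)-dione, present as its lithium then titanium enolate (C5 planar, not a fixed stereocenter) | CC(C)C(=O)C1OC(=O)C(CC=C(C)C)(CC=C(C)C)C1=O | intermediate
9 | (1R,3R,5R)-3-iodo-4,4-dimethyl-1-(3-methylbut-2-en-1-yl)-5-(2-methylpropanoyl)-6-oxabicyclo[3.2.1]octane-7,8-dione (iodine equatorial, anti to the lactone bridge) | I[C@@H]1C[C@@]2(CC=C(C)C)C(=O)O[C@](C(=O)C(C)C)(C2=O)C1(C)C | intermediate
10 | allyltributylstannane | C=CC[Sn](CCCC)(CCCC)CCCC | starting material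
11 | (1R,3R,5R)-4,4-dimethyl-1-(3-methylbut-2-en-1-yl)-5-(2-methylpropanoyl)-3-(prop-2-en-1-yl)-6-oxabicyclo[3.2.1]octane-7,8-dione | C=CC[C@@H]1C[C@@]2(CC=C(C)C)C(=O)O[C@](C(=O)C(C)C)(C2=O)C1(C)C | intermediate
12 | 2-methylbut-2-ene | CC=C(C)C | starting material
13 | (1R,3R,5R)-4,4-dimethyl-1,3-bis(3-methylbut-2-en-1-yl)-5-(2-methylpropanoyl)-6-oxabicyclo[3.2.1]octane-7,8-dione (CNP0231965.1) | CC(C)=CC[C@@H]1C[C@@]2(CC=C(C)C)C(=O)O[C@](C(=O)C(C)C)(C2=O)C1(C)C | target

**Step count**

Total step count: 6. Longest linear sequence: 6 steps (from 1).

**Steps most likely to fail, with fallbacks**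

The step most at risk is step 4. The level and sense of induction by the titanium enolate are untested for a cyclic β-diketonate and a trisubstituted alkene. O-cyclization through the ring ketone oxygen, or a radical 5-exo pathway from a C5 iodide, could also compete. If the enantiomeric excess is short of complete, 9 is recrystallized. The fallback sets out from 6. The same base-induced Dieckmann closure gives 8, which is protonated with one equivalent of CF3CO2H. It is then cyclized with a stoichiometric chiral selenium electrophile, 2-[(1S)-1-methoxyethyl]phenylselenenyl triflate (from the diselenide, Br2 and AgOTf), in CH2Cl2 at −78 °C, instead of with iodine under titanium control. Seleniranium formation is reversible and only the chair transition state with equatorial selenium closes. The two products that differ in the configuration of the bicycle are now diastereomers and are separated on silica. The (1R,3R,5R) bicyclic C3 aryl selenide F1 is then allylated with Bu3SnCH2CH=CH2 and AIBN, and the route is rejoined at 11.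

The second is step 5. The C3 radical could open by β-scission towards the stabilized C5 diacyl radical, or be reduced, before the stannane traps it. The fallback sets out from 9 and couples it directly with 2 in a nickel-catalysed reductive cross-electrophile coupling (NiBr2(dme), 4,4′-di-tert-butyl-2,2′-bipyridine, Mn powder, DMA, 23 °C). The C3 radical is captured by nickel, and the prenyl group is delivered at its unsubstituted terminus in one bond-forming event from the same open face. This dispenses with the stannane and the metathesis and comes back at 13; it makes no new compound (F0).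

The third is step 2. The hindered diester may hydrolyse sluggishly, or go on to the diacid and decarboxylate. The fallback sets out from 2, which doubly C-alkylates commercial 2,2-dimethyl-1,3-dioxane-4,6-dione (Meldrum's acid; K2CO3, DMF, 23 °C) to give 5,5-diprenyl Meldrum's acid F2. Methanolysis (MeOH, reflux) opens the dioxanedione exactly once, with loss of acetone, and comes back at 4.

**Further compounds**

F1 | step 4 | (1R,3R,5R)-3-({2-[(1S)-1-methoxyethyl]phenyl}selanyl)-4,4-dimethyl-1-(3-methylbut-2-en-1-yl)-5-(2-methylpropanoyl)-6-oxabicyclo[3.2.1]octane-7,8-dione | CO[C@@H](C)c1ccccc1[Se][C@@H]1C[C@@]2(CC=C(C)C)C(=O)O[C@](C(=O)C(C)C)(C2=O)C1(C)C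
F0 | step 5 | none | none
F2 | step 2 | 2,2-dimethyl-5,5-bis(3-methylbut-2-en-1-yl)-1,3-dioxane-4,6-dione | CC(C)=CCC1(CC=C(C)C)C(=O)OC(C)(C)OC1=O
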